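**Retrosynthetic overview**

1. The target is a 5,7-dihydroxyisoflavone whose ring B is a 1,2,3,4-tetrasubstituted resorcinol: C1' is bonded to C3 of the chromone, C2' bears OH, C3' bears the CH2 of ring D and C4' bears the oxygen of ring D. The plan rests on the fact that the C4' oxygen, not the C2' oxygen, closes dihydropyran ring D, a pattern that substitution on a resorcinol cannot fix cleanly.
2. Ring C is closed last from a deoxybenzoin and a one-carbon unit; the deoxybenzoin comes from a ring B arylacetic acid and a phloroglucinol triether (ring A), and the arylacetic acid comes from an aryl methyl ketone by oxidative 1,2-aryl shift.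
3. Ring B is built de novo on the finished chiral ring D: a diene with two exocyclic double bonds (enol ether methylene and bis(silyl) ketene acetal) adds but-3-yn-2-one and aromatises by loss of trimethylsilanol, forming C1'–C2' and C5'–C6'.
4. Ring D comes from prenol: asymmetric epoxidation sets C3'', the epoxy sulfonate alkylates allyl acetoacetate, and the ketone oxygen opens the oxirane at its tertiary carbon.
5. Order of ring formation: D, then B, then C; ring A is bought.

Key step: step 7

Assumption: 1,3,5-tris(benzyloxy)benzene is taken as a catalogue compound.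
Remark: the C3'' hydroxyl is carried as a benzyl ether and the carboxyl group as an allyl ester until the acid is needed; the reasons are given at steps 4 and 5.

**Route**

Step 1
Reactants: 1 3-methylbut-2-en-1-ol (prenol)
Product: 3 [(2S)-3,3-dimethyloxiran-2-yl]methyl 4-methylbenzenesulfonate, via (S)-epoxy alcohol 2 (not isolated)
Conditions: Ti(OiPr)4 (cat.), L-(+)-DIPT (cat.), t-BuOOH, 4 Å MS, CH2Cl2, −20 °C; P(OMe)3; then TsCl, Et3N, DMAP (cat.), −10 °C
Reagents that add atoms: tert-butyl hydroperoxide, CC(C)(C)OO; 4-methylbenzenesulfonyl chloride, Cc1ccc(cc1)S(Cl)(=O)=O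
Why: Katsuki–Sharpless asymmetric epoxidation, in which the titanium complex of L-(+)-tartrate delivers oxygen to the face that gives the 2S oxirane (the same facial sense that converts E-allylic alcohols into 2S,3S epoxy alcohols), so the only stereocentre of the target (later C3'') is set here by the tartrate, and sulfonylation in the same pot avoids isolating the small, water-soluble epoxy alcohol.

Step 2
Reactants: 3 [(2S)-3,3-dimethyloxiran-2-yl]methyl 4-methylbenzenesulfonate; 4 prop-2-enyl 3-oxobutanoate (allyl acetoacetate)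
Product: 5 prop-2-enyl 2-acetyl-3-[(2S)-3,3-dimethyloxiran-2-yl]propanoate (mixture of C2 epimers)
Conditions: NaH, NaI (cat.), THF/DMF, 0 → 50 °C; 4 in excess
Reagents that add atoms: none
Why: Acetoacetic ester alkylation (SN2) at the primary sulfonate carbon, which is activated by the neighbouring oxirane, while the hindered oxirane carbons are not attacked, so the stereocentre is untouched and the new C2 centre, formed as a mixture, disappears in step 3.

Step 3
Reactants: 5 prop-2-enyl 2-acetyl-3-[(2S)-3,3-dimethyloxiran-2-yl]propanoate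
Product: 6 prop-2-enyl (3S)-3-hydroxy-2,2,6-trimethyl-3,4-dihydro-2H-pyran-5-carboxylate
Conditions: BF3·OEt2 (0.3 equiv), CH2Cl2, −40 → 0 °C
Reagents that add atoms: none
Why: Lewis-acid-promoted intramolecular epoxide opening (6-endo oxacyclisation) in which the ketone oxygen attacks the activated oxirane at its tertiary carbon, where positive charge is best stabilised, and loss of the acidic C2 proton gives the vinylogous carbonate, while the C–O bond at the stereocentre is never broken and so keeps the S configuration.

Step 4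
Reactants: 6 prop-2-enyl (3S)-3-hydroxy-2,2,6-trimethyl-3,4-dihydro-2H-pyran-5-carboxylate
Product: 7 prop-2-enyl (3S)-3-(benzyloxy)-2,2,6-trimethyl-3,4-dihydro-2H-pyran-5-carboxylate
Conditions: BnBr, NaH, Bu4NI (cat.), THF/DMF, 0 °C → rt
Reagents that add atoms: benzyl bromide, BrCc1ccccc1
Why: Williamson etherification of the secondary alkoxide in the presence of the halide, the benzyl ether being chosen because it should survive the amide base of step 6, the acidic methanol of step 9 and the acids of steps 11 and 12, and leaves in the final hydrogenolysis.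

Step 5
Reactants: 7 prop-2-enyl (3S)-3-(benzyloxy)-2,2,6-trimethyl-3,4-dihydro-2H-pyran-5-carboxylate
Product: 8 (3S)-3-(benzyloxy)-2,2,6-trimethyl-3,4-dihydro-2H-pyran-5-carboxylic acid
Conditions: Pd(PPh3)4 (cat.), morpholine, THF, rt; citric acid work-up
Reagents that add atoms: none
Why: Tsuji–Trost deallylation, in which the palladium catalyst ionises the allyl ester to a π-allyl complex that morpholine captures, freeing the acid under neutral conditions that leave the enol ether and the benzyl ether alone.

Step 6
Reactants: 8 (3S)-3-(benzyloxy)-2,2,6-trimethyl-3,4-dihydro-2H-pyran-5-carboxylic acid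
Product: 10 (5S)-5-(benzyloxy)-3-[bis(trimethylsilyloxy)methylidene]-6,6-dimethyl-2-methylideneoxane, via dilithium dienediolate 9 (not isolated)
Conditions: LiN(iPr)2 (2.2 equiv), THF, −78 → 0 °C; Me3SiCl (2.5 equiv), −78 °C → rt; filtered under argon and used crude
Reagents that add atoms: chlorotrimethylsilane, C[Si](C)(C)Cl
Why: Double deprotonation (the acid, then the C6 methyl group, which is the vinylogous γ-position of the β-alkoxyacrylate) gives a dienediolate that the chlorosilane traps on both oxygens, which is the standard preparation of bis(silyl) ketene acetals and the same γ-deprotonation by which 1-silyloxy-1,3-dialkoxybutadienes are made from 3-alkoxycrotonates.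

Step 7
Reactants: 10 (5S)-5-(benzyloxy)-3-[bis(trimethylsilyloxy)methylidene]-6,6-dimethyl-2-methylideneoxane; 11 but-3-yn-2-one
Product: 14 1-[(3S)-3-(benzyloxy)-5-hydroxy-2,2-dimethyl-3,4-dihydro-2H-chromen-6-yl]ethanone, via cycloadduct 12 (not isolated), via aryl silyl ether 13 (not isolated)
Conditions: toluene, −20 °C → rt; then 1 M HCl, THF, rt
Reagents that add atoms: none
Why: Because the two C=C bonds of 10 are exocyclic to neighbouring carbons of ring D, the diene cannot leave the cisoid geometry; its methylene carbon, the most nucleophilic position of this 1,1,3-trioxygenated diene, bonds to the unsubstituted β-carbon of the ynone (C5'–C6') and the ketene-acetal carbon bonds to the acyl-bearing carbon (C1'–C2') in a [4+2] cycloaddition whose two bonds are formed to very different extents in the transition state, closing ring B as a six-membered carbocycle. The closest known reaction type is the Diels–Alder addition of oxygenated ketene-acetal dienes to acetylenic ketones and esters followed by aromatisation, which gives salicylate-type arenes. Cycloadduct 12 is a 1,4-cyclohexadiene with two silyloxy groups on C2' and a CH2 at C5', so 1,4-elimination of trimethylsilanol aromatises it to 13, and dilute acid frees the phenol, which is held by a hydrogen bond to the acetyl group. No stereocentre is formed, and the benzyl-protected C3'' centre lies outside the reacting atoms. The selectivity required is regiochemical: the acetyl group ends up beside the C2' oxygen because of the matched polarisation of diene and ynone, and the ring D oxygen is on C4' because the carbon that becomes C4' carries it before ring B exists.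

Step 8
Reactants: 14 1-[(3S)-3-(benzyloxy)-5-hydroxy-2,2-dimethyl-3,4-dihydro-2H-chromen-6-yl]ethanone
Product: 15 1-[(3S)-3,5-bis(benzyloxy)-2,2-dimethyl-3,4-dihydro-2H-chromen-6-yl]ethanone
Conditions: BnBr, K2CO3, DMF, 60 °C
Reagents that add atoms: benzyl bromide, BrCc1ccccc1
Why: Williamson O-benzylation of the hydrogen-bonded phenol, needed because a free phenol would be oxidised in step 9 and a free C2' hydroxyl would later cyclise onto the benzylic ketone.

Step 9
Reactants: 15 1-[(3S)-3,5-bis(benzyloxy)-2,2-dimethyl-3,4-dihydro-2H-chromen-6-yl]ethanone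
Product: 16 methyl 2-[(3S)-3,5-bis(benzyloxy)-2,2-dimethyl-3,4-dihydro-2H-chromen-6-yl]acetate
Conditions: Tl(NO3)3·3H2O, MeOH/HC(OMe)3, rt
Reagents that add atoms: methanol, CO
Why: Oxidative 1,2-aryl shift of an aryl methyl ketone with thallium trinitrate, in which the ketone forms its methyl enol ether, trivalent thallium adds to it, and the electron-rich aryl group migrates as monovalent thallium leaves to give the methyl arylacetate, with neither benzyl ether nor the stereocentre involved.

Step 10
Reactants: 16 methyl 2-[(3S)-3,5-bis(benzyloxy)-2,2-dimethyl-3,4-dihydro-2H-chromen-6-yl]acetate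
Product: 17 2-[(3S)-3,5-bis(benzyloxy)-2,2-dimethyl-3,4-dihydro-2H-chromen-6-yl]acetic acid
Conditions: LiOH, THF/MeOH/H2O, rt; then 1 M HCl
Reagents that add atoms: lithium hydroxide, [Li+].[OH-]
Why: Saponification of an unhindered methyl ester, with nothing else in the molecule labile to aqueous base.

Step 11
Reactants: 17 2-[(3S)-3,5-bis(benzyloxy)-2,2-dimethyl-3,4-dihydro-2H-chromen-6-yl]acetic acid; 18 1,3,5-tris(benzyloxy)benzene
Product: 20 2-[(3S)-3,5-bis(benzyloxy)-2,2-dimethyl-3,4-dihydro-2H-chromen-6-yl]-1-[2,4,6-tris(benzyloxy)phenyl]ethanone, via mixed anhydride 19 (not isolated)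
Conditions: (CF3CO)2O, CH2Cl2, 0 °C → rt; 18 in excess
Reagents that add atoms: none
Why: Friedel–Crafts acylation through the mixed trifluoroacetic anhydride, which the very nucleophilic phloroglucinol triether should capture at room temperature without a metal halide so that the benzyl ethers and ring D survive, and since the three free positions of 18 are equivalent only one ketone can form.

Step 12
Reactants: 20 2-[(3S)-3,5-bis(benzyloxy)-2,2-dimethyl-3,4-dihydro-2H-chromen-6-yl]-1-[2,4,6-tris(benzyloxy)phenyl]ethanone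
Product: 21 2-[(3S)-3,5-bis(benzyloxy)-2,2-dimethyl-3,4-dihydro-2H-chromen-6-yl]-1-[2,4-bis(benzyloxy)-6-hydroxyphenyl]ethanone
Conditions: BCl3 (1.1 equiv), CH2Cl2, −78 °C; then H2O
Reagents that add atoms: none
Why: Chelation-controlled ether cleavage, in which BCl3 bound between the ketone oxygen and one ortho benzyloxy oxygen removes only that benzyl group at low temperature, the resulting boron chelate then shields the second, equivalent ortho ether, and the ethers that cannot chelate react far more slowly.

Step 13
Reactants: 21 2-[(3S)-3,5-bis(benzyloxy)-2,2-dimethyl-3,4-dihydro-2H-chromen-6-yl]-1-[2,4-bis(benzyloxy)-6-hydroxyphenyl]ethanone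
Product: 23 5,7-bis(benzyloxy)-3-[(3S)-3,5-bis(benzyloxy)-2,2-dimethyl-3,4-dihydro-2H-chromen-6-yl]-4H-chromen-4-one, via enaminone 22 (not isolated)
Conditions: Me2NCH(OMe)2, toluene, 90 °C
Reagents that add atoms: N,N-dimethylformamide dimethyl acetal, COC(OC)N(C)C
Why: Condensation of the activated methylene with the formamide acetal gives an enaminone whose β-carbon is attacked by the ortho phenol with loss of dimethylamine, closing ring C by addition–elimination in the standard deoxybenzoin route to isoflavones.

Step 14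
Reactants: 23 5,7-bis(benzyloxy)-3-[(3S)-3,5-bis(benzyloxy)-2,2-dimethyl-3,4-dihydro-2H-chromen-6-yl]-4H-chromen-4-one
Product: 24 3-[(3S)-3,5-dihydroxy-2,2-dimethyl-3,4-dihydro-2H-chromen-6-yl]-5,7-dihydroxy-4H-chromen-4-one (target, CNP0318808.1)
Conditions: H2 (1 atm), Pd/C, EtOAc/MeOH, rt
Reagents that add atoms: none
Why: Catalytic hydrogenolysis of the three aryl benzyl ethers and the alkyl benzyl ether, stopped when the last ether is gone so that the more slowly reduced C2–C3 double bond of the chromone is kept, and the stereocentre, which is not benzylic, is not touched.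

**Compound list**

1 | 3-methylbut-2-en-1-ol (prenol) | CC(C)=CCO | starting material
2 | [(2S)-3,3-dimethyloxiran-2-yl]methanol | CC1(C)O[C@H]1CO | intermediate (not isolated)
3 | [(2S)-3,3-dimethyloxiran-2-yl]methyl 4-methylbenzenesulfonate | CC1(C)O[C@H]1COS(=O)(=O)c2ccc(C)cc2 | intermediate
4 | prop-2-enyl 3-oxobutanoate (allyl acetoacetate) | CC(=O)CC(=O)OCC=C | starting material
5 | prop-2-enyl 2-acetyl-3-[(2S)-3,3-dimethyloxiran-2-yl]propanoate (C2 epimers) | CC(=O)C(C[C@@H]1OC1(C)C)C(=O)OCC=C | intermediate
6 | prop-2-enyl (3S)-3-hydroxy-2,2,6-trimethyl-3,4-dihydro-2H-pyran-5-carboxylate | CC1=C(C(=O)OCC=C)C[C@H](O)C(C)(C)O1 | intermediate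
7 | prop-2-enyl (3S)-3-(benzyloxy)-2,2,6-trimethyl-3,4-dihydro-2H-pyran-5-carboxylate | CC1=C(C(=O)OCC=C)C[C@H](OCc2ccccc2)C(C)(C)O1 | intermediate
8 | (3S)-3-(benzyloxy)-2,2,6-trimethyl-3,4-dihydro-2H-pyran-5-carboxylic acid | CC1=C(C(=O)O)C[C@H](OCc2ccccc2)C(C)(C)O1 | intermediate
9 | dilithium dienediolate of 8 | [Li+].[Li+].C=C1OC(C)(C)[C@@H](OCc2ccccc2)CC1=C([O-])[O-] | intermediate (not isolated)
10 | (5S)-5-(benzyloxy)-3-[bis(trimethylsilyloxy)methylidene]-6,6-dimethyl-2-methylideneoxane | C=C1OC(C)(C)[C@@H](OCc2ccccc2)CC1=C(O[Si](C)(C)C)O[Si](C)(C)C | intermediate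
11 | but-3-yn-2-one | CC(=O)C#C | starting material
12 | 1-[(3S)-3-(benzyloxy)-2,2-dimethyl-5,5-bis(trimethylsilyloxy)-3,4,5,8-tetrahydro-2H-chromen-6-yl]ethanone (cycloadduct) | CC1(C)OC2=C(C[C@@H]1OCc3ccccc3)C(O[Si](C)(C)C)(O[Si](C)(C)C)C(C(C)=O)=CC2 | intermediate (not isolated)
13 | 1-[(3S)-3-(benzyloxy)-2,2-dimethyl-5-(trimethylsilyloxy)-3,4-dihydro-2H-chromen-6-yl]ethanone | CC1(C)Oc2ccc(C(C)=O)c(O[Si](C)(C)C)c2C[C@@H]1OCc3ccccc3 | intermediate (not isolated)
14 | 1-[(3S)-3-(benzyloxy)-5-hydroxy-2,2-dimethyl-3,4-dihydro-2H-chromen-6-yl]ethanone | CC1(C)Oc2ccc(C(C)=O)c(O)c2C[C@@H]1OCc3ccccc3 | intermediate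
15 | 1-[(3S)-3,5-bis(benzyloxy)-2,2-dimethyl-3,4-dihydro-2H-chromen-6-yl]ethanone | CC1(C)Oc2ccc(C(C)=O)c(OCc3ccccc3)c2C[C@@H]1OCc4ccccc4 | intermediate
16 | methyl 2-[(3S)-3,5-bis(benzyloxy)-2,2-dimethyl-3,4-dihydro-2H-chromen-6-yl]acetate | CC1(C)Oc2ccc(CC(=O)OC)c(OCc3ccccc3)c2C[C@@H]1OCc4ccccc4 | intermediate
17 | 2-[(3S)-3,5-bis(benzyloxy)-2,2-dimethyl-3,4-dihydro-2H-chromen-6-yl]acetic acid | CC1(C)Oc2ccc(CC(=O)O)c(OCc3ccccc3)c2C[C@@H]1OCc4ccccc4 | intermediate
18 | 1,3,5-tris(benzyloxy)benzene | c1ccc(COc2cc(OCc3ccccc3)cc(OCc4ccccc4)c2)cc1 | starting material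
19 | mixed anhydride of 17 with trifluoroacetic acid | CC1(C)Oc2ccc(CC(=O)OC(=O)C(F)(F)F)c(OCc3ccccc3)c2C[C@@H]1OCc4ccccc4 | intermediate (not isolated)
20 | 2-[(3S)-3,5-bis(benzyloxy)-2,2-dimethyl-3,4-dihydro-2H-chromen-6-yl]-1-[2,4,6-tris(benzyloxy)phenyl]ethanone | CC1(C)Oc2ccc(CC(=O)c5c(OCc6ccccc6)cc(OCc7ccccc7)cc5OCc8ccccc8)c(OCc3ccccc3)c2C[C@@H]1OCc4ccccc4 | intermediate
21 | 2-[(3S)-3,5-bis(benzyloxy)-2,2-dimethyl-3,4-dihydro-2H-chromen-6-yl]-1-[2,4-bis(benzyloxy)-6-hydroxyphenyl]ethanone | CC1(C)Oc2ccc(CC(=O)c5c(O)cc(OCc6ccccc6)cc5OCc7ccccc7)c(OCc3ccccc3)c2C[C@@H]1OCc4ccccc4 | intermediate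
22 | 2-[(3S)-3,5-bis(benzyloxy)-2,2-dimethyl-3,4-dihydro-2H-chromen-6-yl]-1-[2,4-bis(benzyloxy)-6-hydroxyphenyl]-3-(dimethylamino)prop-2-en-1-one | CC1(C)Oc2ccc(C(=CN(C)C)C(=O)c5c(O)cc(OCc6ccccc6)cc5OCc7ccccc7)c(OCc3ccccc3)c2C[C@@H]1OCc4ccccc4 | intermediate (not isolated)
23 | 5,7-bis(benzyloxy)-3-[(3S)-3,5-bis(benzyloxy)-2,2-dimethyl-3,4-dihydro-2H-chromen-6-yl]-4H-chromen-4-one | CC1(C)Oc2ccc(-c5coc6cc(OCc7ccccc7)cc(OCc8ccccc8)c6c5=O)c(OCc3ccccc3)c2C[C@@H]1OCc4ccccc4 | intermediate
24 | 3-[(3S)-3,5-dihydroxy-2,2-dimethyl-3,4-dihydro-2H-chromen-6-yl]-5,7-dihydroxy-4H-chromen-4-one | CC1(C)Oc2ccc(-c3coc4cc(O)cc(O)c4c3=O)c(O)c2C[C@@H]1O | target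

**Step count**

Total: 14 steps. Longest linear sequence: 14 steps (1 → 24); compounds 4, 11 and 18 enter as bought materials.

**Steps most likely to fail**

Step 7 (key step). After the first C–C bond forms, a silyl group may move to the allenolate oxygen faster than the second bond closes, which would leave an open-chain Michael adduct; the diene may also hydrolyse before it reacts. The fallback builds ring B in two polar stages and sets out from ester 7. LiN(iPr)2 and Me3SiCl in THF at −78 °C should give, by the same γ-deprotonation, the allyl trimethylsilyl ketene acetal F1. TiCl4 in CH2Cl2 at −78 °C should then promote a vinylogous Mukaiyama addition of its methylene carbon to commercial 4,4-dimethoxybutan-2-one, giving prop-2-enyl (3S)-3-(benzyloxy)-6-(2-methoxy-4-oxopentyl)-2,2-dimethyl-3,4-dihydro-2H-pyran-5-carboxylate F2. KOtBu in THF should close ring B by intramolecular Claisen condensation of the ketone α-methylene onto the allyl ester, giving the cyclic β-diketone F3, which loses methanol and tautomerises to phenol 14, where the route is rejoined.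

Step 3. The ketone oxygen may attack the secondary oxirane carbon instead (5-exo opening), which would give a dihydrofuran with a hydroxyisopropyl group and invert the stereocentre; a hydride shift to a ketone is a second possible diversion. The fallback makes the six-membered ring the only possible outcome and sets out from tosylate 3. HClO4 (cat.) in THF/H2O should open the oxirane by attack of water at the tertiary carbon, leaving the C–O bond at the stereocentre intact, to give (2S)-2,3-dihydroxy-3-methylbutyl 4-methylbenzenesulfonate F4. Benzyl 2,2,2-trichloroacetimidate with catalytic TfOH should etherify the secondary hydroxyl in preference to the tertiary one, giving (2S)-2-(benzyloxy)-3-hydroxy-3-methylbutyl 4-methylbenzenesulfonate F5. Alkylation of 4 (NaH, NaI, DMF, 60 °C) should give prop-2-enyl (4S)-2-acetyl-4-(benzyloxy)-5-hydroxy-5-methylhexanoate F6. Pyridinium 4-methylbenzenesulfonate in toluene at reflux with removal of water should then condense the tertiary hydroxyl with the ketone to the cyclic enol ether, rejoining the route at benzyl ether 7.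

Step 9. The thallium salt may attack the electron-rich ring at C5', or enol ether formation at the ortho-substituted ketone may be slow, so that the aryl shift is incomplete. The fallback replaces the aryl shift by a carbonyl transposition and sets out from ketone 15. A Willgerodt–Kindler reaction (S8, morpholine, 130 °C) should give 2-[(3S)-3,5-bis(benzyloxy)-2,2-dimethyl-3,4-dihydro-2H-chromen-6-yl]-1-(morpholin-4-yl)ethanethione F7. KOH in aqueous ethanol at reflux followed by acidification should give acid 17, where the route is rejoined without passing through ester 16.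

**Further compounds**

F1 | step 7 | (5S)-5-(benzyloxy)-6,6-dimethyl-2-methylidene-3-[(prop-2-enyloxy)(trimethylsilyloxy)methylidene]oxane | C=CCOC(O[Si](C)(C)C)=C1C[C@H](OCc2ccccc2)C(C)(C)OC1=C
F2 | step 7 | prop-2-enyl (3S)-3-(benzyloxy)-6-(2-methoxy-4-oxopentyl)-2,2-dimethyl-3,4-dihydro-2H-pyran-5-carboxylate | C=CCOC(=O)C1=C(CC(OC)CC(C)=O)OC(C)(C)[C@@H](OCc2ccccc2)C1
F3 | step 7 | (3S)-6-acetyl-3-(benzyloxy)-7-methoxy-2,2-dimethyl-2,3,4,6,7,8-hexahydro-5H-chromen-5-one | COC1CC2=C(C[C@H](OCc3ccccc3)C(C)(C)O2)C(=O)C1C(C)=O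
F4 | step 3 | (2S)-2,3-dihydroxy-3-methylbutyl 4-methylbenzenesulfonate | CC(C)(O)[C@@H](O)COS(=O)(=O)c1ccc(C)cc1
F5 | step 3 | (2S)-2-(benzyloxy)-3-hydroxy-3-methylbutyl 4-methylbenzenesulfonate | CC(C)(O)[C@@H](OCc1ccccc1)COS(=O)(=O)c2ccc(C)cc2
F6 | step 3 | prop-2-enyl (4S)-2-acetyl-4-(benzyloxy)-5-hydroxy-5-methylhexanoate | CC(=O)C(C[C@H](OCc1ccccc1)C(C)(C)O)C(=O)OCC=C
F7 | step 9 | 2-[(3S)-3,5-bis(benzyloxy)-2,2-dimethyl-3,4-dihydro-2H-chromen-6-yl]-1-(morpholin-4-yl)ethanethione | CC1(C)Oc2ccc(CC(=S)N5CCOCC5)c(OCc3ccccc3)c2C[C@@H]1OCc4ccccc4
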